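**Retrosynthetic overview**
1. The C2'=C3' alkene is made last (Horner–Wadsworth–Emmons), splitting the target into phosphonoacetate 19 of the hydroxy-lactone and enal 30; two silyl ethers come off in the final step.
2. The δ-lactone (the only ring, closed in step 9) comes from homoallylic alcohol 14: light-driven hydrocarboxylation of the vinyl group makes C2–C3 and the acid closes on O-6. C5–C6 (both stereocentres) come from a Felkin-controlled syn γ-silyloxyallylation of aldehyde 10.
3. Aldehyde 10: C7–C8 by invertive coupling of (S)-lactate triflate 2 with the Grignard reagent from bromide 6; C10–C11 by nickel/photoredox coupling of bromohydrin 3 with (E)-2-bromobut-2-ene.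
4. Enal 30: C5'–C6' by sensitised photoaddition of the 1,3-dioxolan-2-yl radical to butenolide 20 (sets C6'), then lactone reduction, glycol cleavage/reduction, silylation, acetal cleavage and Wittig olefination.
5. Ring order: the butenolide ring of 20 is opened (step 13) and its stereocentre excised (step 14); the δ-lactone is the single ring formed.

Assumption: locants C2–C13 (lactone and side chain) and C1'–C8' (acyl chain) are used; 3, 4 (pure E isomer), 20 and 29 are taken as purchasable.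

**Route**

Step 1
Reactants: 1 tert-butyl (2S)-2-hydroxypropanoate
Product: 2 tert-butyl (2S)-2-{[(trifluoromethyl)sulfonyl]oxy}propanoate
Conditions: Tf2O, 2,6-lutidine, CH2Cl2, −78 to 0 °C
Reagents that add atoms: trifluoromethanesulfonic anhydride, O=S(=O)(OS(=O)(=O)C(F)(F)F)C(F)(F)F
Why: O-sulfonylation of the lactate hydroxyl with a hindered base does not touch the C–O stereocentre (triflate formation, retention).

Step 2
Reactants: 3 (2S)-3-bromo-2-methylpropan-1-ol; 4 (E)-2-bromobut-2-ene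
Product: 5 (2R,4E)-2,4-dimethylhex-4-en-1-ol
Conditions: NiCl2·(MeOCH2CH2OMe) (5 mol %), 4,4'-di-tert-butyl-2,2'-bipyridine (5 mol %), Ir[dF(CF3)ppy]2(dtbbpy)PF6 (1 mol %), (Me3Si)3SiH, Na2CO3, DME, blue LEDs (450 nm), 25 °C
Reagents that add atoms: none
Why: Nickel/photoredox cross-electrophile coupling in which a photogenerated silyl radical abstracts Br from the primary bromide, the alkyl radical is captured by the alkenylnickel species from 4 and reductive elimination forms C10–C11 with retention of the E geometry; the stereocentre is β to the radical and untouched (the descriptor changes only through CIP priorities).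

Step 3
Reactants: 5 (2R,4E)-2,4-dimethylhex-4-en-1-ol
Product: 6 (2E,5R)-6-bromo-3,5-dimethylhex-2-ene
Conditions: CBr4, PPh3, CH2Cl2, 0 °C
Reagents that add atoms: carbon tetrabromide, BrC(Br)(Br)Br
Why: Appel bromination of a primary alcohol under neutral conditions leaves the β-stereocentre and the trisubstituted alkene alone.

Step 4
Reactants: 6 (2E,5R)-6-bromo-3,5-dimethylhex-2-ene; 2 tert-butyl (2S)-2-{[(trifluoromethyl)sulfonyl]oxy}propanoate
Product: 8 tert-butyl (2S,4S,6E)-2,4,6-trimethyloct-6-enoate, via alkylmagnesium bromide 7 (not isolated)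
Conditions: Mg, THF, 40 °C; then 2, ZnCl2 (5 mol %), THF, 0 °C
Reagents that add atoms: none
Why: ZnCl2-catalysed SN2 coupling of a Grignard reagent (as triorganozincate) with an α-triflyloxy ester proceeds with clean inversion, so the bought lactate centre becomes C-7 (S), and the tert-butyl ester resists carbonyl addition.

Step 5
Reactants: 8 tert-butyl (2S,4S,6E)-2,4,6-trimethyloct-6-enoate
Product: 9 (2S,4S,6E)-2,4,6-trimethyloct-6-en-1-ol
Conditions: LiAlH4, THF, 0 °C to rt
Reagents that add atoms: none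
Why: Hydride reduction of the hindered ester to the primary alcohol cannot epimerise the α-centre.

Step 6
Reactants: 9 (2S,4S,6E)-2,4,6-trimethyloct-6-en-1-ol
Product: 10 (2S,4S,6E)-2,4,6-trimethyloct-6-enal
Conditions: TEMPO (10 mol %), PhI(OAc)2, CH2Cl2, rt
Reagents that add atoms: none
Why: Oxoammonium (TEMPO) oxidation stops at the aldehyde under near-neutral conditions, spares the alkene and does not epimerise C-7; 10 is used at once.

Step 7
Reactants: 11 tert-butyldimethyl(prop-2-en-1-yloxy)silane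
Product: 13 tert-butyldimethyl{[(1Z)-3-(tributylstannyl)prop-1-en-1-yl]oxy}silane, via oxyallyllithium 12 (not isolated)
Conditions: s-BuLi, THF/HMPA, −78 °C; then Bu3SnCl, −78 °C
Reagents that add atoms: tributyltin chloride, CCCC[Sn](Cl)(CCCC)CCCC
Why: Kinetic deprotonation of the allyl silyl ether gives the O-coordinated Z allyllithium, which is stannylated at the carbon remote from oxygen (allylic metalation/γ-stannylation).

Step 8
Reactants: 10 (2S,4S,6E)-2,4,6-trimethyloct-6-enal; 13 tert-butyldimethyl{[(1Z)-3-(tributylstannyl)prop-1-en-1-yl]oxy}silane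
Product: 14 (3R,4R,5S,7S,9E)-3-{[tert-butyl(dimethyl)silyl]oxy}-5,7,9-trimethylundeca-1,9-dien-4-ol
Conditions: BF3·OEt2, CH2Cl2, −78 °C; aq. NaHCO3
Reagents that add atoms: none
Why: Lewis-acid-promoted γ-oxyallylstannane addition through an open antiperiplanar transition state gives the 5,6-syn diol monoether, and Felkin–Anh attack on the α-methyl aldehyde places O-6 syn to the C-7 methyl, so C-5 (R) and C-6 (R) are set by the lactate-derived centre (about 5:1 expected, minor isomers removed by chromatography).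

Step 9
Reactants: 14 (3R,4R,5S,7S,9E)-3-{[tert-butyl(dimethyl)silyl]oxy}-5,7,9-trimethylundeca-1,9-dien-4-ol
Product: 16 (5R,6R)-5-{[tert-butyl(dimethyl)silyl]oxy}-6-[(2S,4S,6E)-4,6-dimethyloct-6-en-2-yl]oxan-2-one, via hydroxy acid 15 (not isolated)
Conditions: HCO2K (5 equiv), 4CzIPN (2 mol %), i-Pr3SiSH (10 mol %), DMSO, blue LEDs (450 nm), 25 °C; then aq. HCl (pH 3), PPTS (cat.), toluene, 40 °C
Reagents that add atoms: potassium formate, [K+].[O-]C=O
Why: Proposed new method: photocatalytic formate hydrocarboxylation of the vinyl group of a 1,2-dioxygenated homoallylic alcohol telescoped into δ-lactonisation — excited 4CzIPN oxidises the thiolate, the bulky silanethiyl radical abstracts H from formate, the nucleophilic CO2 radical anion adds to the unhindered CH2 terminus (far faster than to the trisubstituted alkene), the C-4 radical is reduced by the thiol, and on acidification the acid can close only on O-6 because O-5 is silylated, forming C2–C3 and the ring without touching C-5 or C-6; closest known reaction type: thiol-co-catalysed photochemical anti-Markovnikov hydrocarboxylation of alkenes with formate salts, not shown on this substrate class or with in-flask lactone closure.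

Step 10
Reactants: 16 (5R,6R)-5-{[tert-butyl(dimethyl)silyl]oxy}-6-[(2S,4S,6E)-4,6-dimethyloct-6-en-2-yl]oxan-2-one
Product: 17 (5R,6R)-6-[(2S,4S,6E)-4,6-dimethyloct-6-en-2-yl]-5-hydroxyoxan-2-one
Conditions: HF·pyridine, pyridine, THF, 0 °C
Reagents that add atoms: none
Why: Buffered fluoride desilylation frees O-5 under weakly acidic conditions that minimise γ-translactonisation; 17 is acylated without storage.

Step 11
Reactants: 17 (5R,6R)-6-[(2S,4S,6E)-4,6-dimethyloct-6-en-2-yl]-5-hydroxyoxan-2-one; 18 2-(diethoxyphosphoryl)acetic acid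
Product: 19 (2R,3R)-2-[(2S,4S,6E)-4,6-dimethyloct-6-en-2-yl]-6-oxooxan-3-yl 2-(diethoxyphosphoryl)acetate
Conditions: DCC, DMAP (5 mol %), CH2Cl2, 0 °C to rt
Reagents that add atoms: none
Why: Steglich esterification with the small, highly activated phosphonoacetic acid acylates the hindered secondary hydroxyl quickly with retention at C-5.

Step 12
Reactants: 20 (5S)-5-(hydroxymethyl)furan-2(5H)-one; 21 1,3-dioxolane
Product: 22 (4S,5S)-4-(1,3-dioxolan-2-yl)-5-(hydroxymethyl)oxolan-2-one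
Conditions: Ph2CO (15 mol %), hν (350 nm, Pyrex), neat 21, degassed, 10 °C
Reagents that add atoms: none
Why: Triplet benzophenone abstracts the acetal hydrogen of 21 and the nucleophilic dioxolan-2-yl radical adds to C-4 of the butenolide anti to the C-5 hydroxymethyl group (photochemical Giese-type conjugate addition), so the future C-6' is set by the bought stereocentre.

Step 13
Reactants: 22 (4S,5S)-4-(1,3-dioxolan-2-yl)-5-(hydroxymethyl)oxolan-2-one
Product: 23 (2S,3S)-3-(1,3-dioxolan-2-yl)pentane-1,2,5-triol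
Conditions: LiBH4, THF, 0 °C to rt; MeOH quench
Reagents that add atoms: none
Why: Borohydride reduction opens the lactone to the diol (the future CH2CH2OH arm) and leaves the acetal intact.

Step 14
Reactants: 23 (2S,3S)-3-(1,3-dioxolan-2-yl)pentane-1,2,5-triol
Product: 25 (2S)-2-(1,3-dioxolan-2-yl)butane-1,4-diol, via lactol 24 (not isolated)
Conditions: NaIO4, NaHCO3, THF/H2O, 0 °C; then NaBH4, 0 °C
Reagents that add atoms: none
Why: Malaprade glycol cleavage excises the controlling carbinol carbon's neighbour as formaldehyde, and the resulting aldehyde, held as its lactol, is reduced at once so the α-centre cannot epimerise.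

Step 15
Reactants: 25 (2S)-2-(1,3-dioxolan-2-yl)butane-1,4-diol
Product: 26 2-[(2S)-1,4-bis{[tert-butyl(dimethyl)silyl]oxy}butan-2-yl]-1,3-dioxolane
Conditions: TBSCl, imidazole, DMF, rt
Reagents that add atoms: tert-butyldimethylsilyl chloride, CC(C)(C)[Si](C)(C)Cl
Why: Standard silylation of both primary hydroxyls under basic conditions, which also prevents acid-induced cyclisation onto the acetal.

Step 16
Reactants: 26 2-[(2S)-1,4-bis{[tert-butyl(dimethyl)silyl]oxy}butan-2-yl]-1,3-dioxolane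
Product: 28 (2S)-4-{[tert-butyl(dimethyl)silyl]oxy}-2-({[tert-butyl(dimethyl)silyl]oxy}methyl)butanal, via pyridinium salt 27 (not isolated)
Conditions: Et3SiOTf, 2,4,6-collidine, CH2Cl2, 0 °C; then H2O
Reagents that add atoms: water, O
Why: Silyl triflate/collidine acetal cleavage runs through a pyridinium N,O-acetal that water hydrolyses at 0 °C in a basic medium, so the silyl ethers and the α-stereocentre survive.

Step 17
Reactants: 28 (2S)-4-{[tert-butyl(dimethyl)silyl]oxy}-2-({[tert-butyl(dimethyl)silyl]oxy}methyl)butanal; 29 2-(triphenyl-λ5-phosphanylidene)propanal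
Product: 30 (2E,4R)-6-{[tert-butyl(dimethyl)silyl]oxy}-4-({[tert-butyl(dimethyl)silyl]oxy}methyl)-2-methylhex-2-enal
Conditions: toluene, 90 °C
Reagents that add atoms: none
Why: Wittig olefination with a formyl-stabilised ylide gives the E trisubstituted enal (C4'=C5') without base strong enough to epimerise C-6'.

Step 18
Reactants: 19 (2R,3R)-2-[(2S,4S,6E)-4,6-dimethyloct-6-en-2-yl]-6-oxooxan-3-yl 2-(diethoxyphosphoryl)acetate; 30 (2E,4R)-6-{[tert-butyl(dimethyl)silyl]oxy}-4-({[tert-butyl(dimethyl)silyl]oxy}methyl)-2-methylhex-2-enal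
Product: 31 (2R,3R)-2-[(2S,4S,6E)-4,6-dimethyloct-6-en-2-yl]-6-oxooxan-3-yl (2E,4E,6R)-8-{[tert-butyl(dimethyl)silyl]oxy}-6-({[tert-butyl(dimethyl)silyl]oxy}methyl)-4-methylocta-2,4-dienoate
Conditions: LiCl, i-Pr2NEt, MeCN, rt
Reagents that add atoms: none
Why: Horner–Wadsworth–Emmons olefination under mild LiCl/amine (Masamune–Roush) conditions joins the two halves with E selectivity at C2'=C3' and tolerates the lactone and ester.

Step 19
Reactants: 31 (2R,3R)-2-[(2S,4S,6E)-4,6-dimethyloct-6-en-2-yl]-6-oxooxan-3-yl (2E,4E,6R)-8-{[tert-butyl(dimethyl)silyl]oxy}-6-({[tert-butyl(dimethyl)silyl]oxy}methyl)-4-methylocta-2,4-dienoate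
Product: 32 (2R,3R)-2-[(2S,4S,6E)-4,6-dimethyloct-6-en-2-yl]-6-oxooxan-3-yl (2E,4E,6R)-8-hydroxy-6-(hydroxymethyl)-4-methylocta-2,4-dienoate
Conditions: HF·pyridine, pyridine, THF, 0 °C to rt
Reagents that add atoms: none
Why: Buffered fluoride removes both primary silyl ethers without acyl migration, lactone opening or diene isomerisation (global desilylation).

**Compound list**
1 | tert-butyl (2S)-2-hydroxypropanoate | C[C@H](O)C(=O)OC(C)(C)C | starting material
2 | tert-butyl (2S)-2-{[(trifluoromethyl)sulfonyl]oxy}propanoate | C[C@H](OS(=O)(=O)C(F)(F)F)C(=O)OC(C)(C)C | intermediate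
3 | (2S)-3-bromo-2-methylpropan-1-ol | C[C@@H](CO)CBr | starting material
4 | (E)-2-bromobut-2-ene | C/C=C(\C)Br | starting material
5 | (2R,4E)-2,4-dimethylhex-4-en-1-ol | C/C=C(\C)C[C@@H](C)CO | intermediate
6 | (2E,5R)-6-bromo-3,5-dimethylhex-2-ene | C/C=C(\C)C[C@@H](C)CBr | intermediate
7 | [(2R,4E)-2,4-dimethylhex-4-en-1-yl]magnesium bromide | C/C=C(\C)C[C@@H](C)C[Mg]Br | intermediate
8 | tert-butyl (2S,4S,6E)-2,4,6-trimethyloct-6-enoate | C/C=C(\C)C[C@@H](C)C[C@H](C)C(=O)OC(C)(C)C | intermediate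
9 | (2S,4S,6E)-2,4,6-trimethyloct-6-en-1-ol | C/C=C(\C)C[C@@H](C)C[C@H](C)CO | intermediate
10 | (2S,4S,6E)-2,4,6-trimethyloct-6-enal | C/C=C(\C)C[C@@H](C)C[C@H](C)C=O | intermediate
11 | tert-butyldimethyl(prop-2-en-1-yloxy)silane | C=CCO[Si](C)(C)C(C)(C)C | starting material
12 | {(2Z)-3-{[tert-butyl(dimethyl)silyl]oxy}prop-2-en-1-yl}lithium | [Li]C/C=C\O[Si](C)(C)C(C)(C)C | intermediate
13 | tert-butyldimethyl{[(1Z)-3-(tributylstannyl)prop-1-en-1-yl]oxy}silane | CCCC[Sn](CCCC)(CCCC)C/C=C\O[Si](C)(C)C(C)(C)C | intermediate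
14 | (3R,4R,5S,7S,9E)-3-{[tert-butyl(dimethyl)silyl]oxy}-5,7,9-trimethylundeca-1,9-dien-4-ol | C/C=C(\C)C[C@@H](C)C[C@H](C)[C@@H](O)[C@H](O[Si](C)(C)C(C)(C)C)C=C | intermediate
15 | (4R,5R,6S,8S,10E)-4-{[tert-butyl(dimethyl)silyl]oxy}-5-hydroxy-6,8,10-trimethyldodec-10-enoic acid | C/C=C(\C)C[C@@H](C)C[C@H](C)[C@@H](O)[C@H](O[Si](C)(C)C(C)(C)C)CCC(=O)O | intermediate
16 | (5R,6R)-5-{[tert-butyl(dimethyl)silyl]oxy}-6-[(2S,4S,6E)-4,6-dimethyloct-6-en-2-yl]oxan-2-one | C/C=C(\C)C[C@@H](C)C[C@H](C)[C@H]1OC(=O)CC[C@H]1O[Si](C)(C)C(C)(C)C | intermediate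
17 | (5R,6R)-6-[(2S,4S,6E)-4,6-dimethyloct-6-en-2-yl]-5-hydroxyoxan-2-one | C/C=C(\C)C[C@@H](C)C[C@H](C)[C@H]1OC(=O)CC[C@H]1O | intermediate
18 | 2-(diethoxyphosphoryl)acetic acid | CCOP(=O)(CC(=O)O)OCC | starting material
19 | (2R,3R)-2-[(2S,4S,6E)-4,6-dimethyloct-6-en-2-yl]-6-oxooxan-3-yl 2-(diethoxyphosphoryl)acetate | C/C=C(\C)C[C@@H](C)C[C@H](C)[C@H]1OC(=O)CC[C@H]1OC(=O)CP(=O)(OCC)OCC | intermediate
20 | (5S)-5-(hydroxymethyl)furan-2(5H)-one | OC[C@H]1OC(=O)C=C1 | starting material
21 | 1,3-dioxolane | C1COCO1 | starting material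
22 | (4S,5S)-4-(1,3-dioxolan-2-yl)-5-(hydroxymethyl)oxolan-2-one | OC[C@H]1OC(=O)C[C@@H]1C2OCCO2 | intermediate
23 | (2S,3S)-3-(1,3-dioxolan-2-yl)pentane-1,2,5-triol | OC[C@@H](O)[C@H](CCO)C1OCCO1 | intermediate
24 | (3S)-3-(1,3-dioxolan-2-yl)oxolan-2-ol (anomer mixture) | OC1OCC[C@@H]1C2OCCO2 | intermediate
25 | (2S)-2-(1,3-dioxolan-2-yl)butane-1,4-diol | OC[C@H](CCO)C1OCCO1 | intermediate
26 | 2-[(2S)-1,4-bis{[tert-butyl(dimethyl)silyl]oxy}butan-2-yl]-1,3-dioxolane | CC(C)(C)[Si](C)(C)OC[C@H](CCO[Si](C)(C)C(C)(C)C)C1OCCO1 | intermediate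
27 | 1-[(2S)-4-{[tert-butyl(dimethyl)silyl]oxy}-2-({[tert-butyl(dimethyl)silyl]oxy}methyl)-1-{2-[(triethylsilyl)oxy]ethoxy}butyl]-2,4,6-trimethylpyridin-1-ium trifluoromethanesulfonate | Cc1cc(C)[n+](c(C)c1)C(OCCO[Si](CC)(CC)CC)[C@H](CO[Si](C)(C)C(C)(C)C)CCO[Si](C)(C)C(C)(C)C.[O-]S(=O)(=O)C(F)(F)F | intermediate
28 | (2S)-4-{[tert-butyl(dimethyl)silyl]oxy}-2-({[tert-butyl(dimethyl)silyl]oxy}methyl)butanal | CC(C)(C)[Si](C)(C)OC[C@H](CCO[Si](C)(C)C(C)(C)C)C=O | intermediate
29 | 2-(triphenyl-λ5-phosphanylidene)propanal | CC(C=O)=P(c1ccccc1)(c1ccccc1)c1ccccc1 | starting material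
30 | (2E,4R)-6-{[tert-butyl(dimethyl)silyl]oxy}-4-({[tert-butyl(dimethyl)silyl]oxy}methyl)-2-methylhex-2-enal | O=C/C(C)=C/[C@H](CO[Si](C)(C)C(C)(C)C)CCO[Si](C)(C)C(C)(C)C | intermediate
31 | (2R,3R)-2-[(2S,4S,6E)-4,6-dimethyloct-6-en-2-yl]-6-oxooxan-3-yl (2E,4E,6R)-8-{[tert-butyl(dimethyl)silyl]oxy}-6-({[tert-butyl(dimethyl)silyl]oxy}methyl)-4-methylocta-2,4-dienoate | C/C=C(\C)C[C@@H](C)C[C@H](C)[C@H]1OC(=O)CC[C@H]1OC(=O)/C=C/C(C)=C/[C@H](CO[Si](C)(C)C(C)(C)C)CCO[Si](C)(C)C(C)(C)C | intermediate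
32 | (2R,3R)-2-[(2S,4S,6E)-4,6-dimethyloct-6-en-2-yl]-6-oxooxan-3-yl (2E,4E,6R)-8-hydroxy-6-(hydroxymethyl)-4-methylocta-2,4-dienoate | C/C=C(\C)C[C@@H](C)C[C@H](C)[C@H]1OC(=O)CC[C@H]1OC(=O)/C=C/C(C)=C/[C@H](CO)CCO | target

**Count and risks**

Total: 19 steps. Longest linear sequence: 11 steps (3 → 5 → 6 → 8 → 9 → 10 → 14 → 16 → 17 → 19 → 31 → 32, that is steps 2–6, 8–11, 18 and 19).

The three steps most likely to fail:

Step 9 (the proposed new step). The thiyl radical may abstract the allylic, α-silyloxy hydrogen at C-5 (epimerisation or enol ether formation), add to the alkenes (thiol–ene product, E/Z scrambling at C11=C12), or the CO2 radical anion may simply be too slow on an unactivated alkene. The fallback uses known chemistry, sets out from 14 and returns at 16: linear-selective hydroformylation of the vinyl group [Rh(acac)(CO)2 (1 mol %), Xantphos, CO/H2 1:1, 20 bar, toluene, 60 °C] gives an aldehyde that closes on O-6 to the δ-lactol F1, and TEMPO/PhI(OAc)2 in CH2Cl2 oxidises F1 to lactone 16.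

Step 8. Felkin control by a lone α-methyl group may be modest and the silyl enol ether stannane is sensitive to BF3, so the syn,syn isomer may be hard to obtain pure. The fallback sets out from 10 and returns at 19, using a closed boron transition state and correcting C-5 during esterification. Aldehyde 10 is warmed (toluene, 25–50 °C) with the known pinacol (E)-[3-(tert-butyldimethylsilyloxy)allyl]boronate to give the 5,6-anti Felkin adduct F2. Hydroformylation as above gives the lactol F3, and TEMPO/PhI(OAc)2 gives the trans silyloxy lactone F4. HF·pyridine gives the trans hydroxy lactone F5, and Mitsunobu esterification with 18 (PPh3, DIAD, toluene, 0 °C) inverts C-5 to give 19.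

Step 10. The free hydroxyl of 17 is γ to the lactone carbonyl and can translactonise to the five-membered lactone, which would put the acyl group on O-6 in step 11. The fallback sets out from 16 and returns at 19, keeping C-2 as an acetal while O-5 is unmasked and acylated. i-Bu2AlH (CH2Cl2, −78 °C) reduces 16 to the δ-lactol F1 (the same compound as above), and MeOH/PPTS gives the methyl acetal F6. Bu4NF in THF gives the acetal alcohol F7, which cannot translactonise, and DCC/DMAP with 18 gives the acetal phosphonoacetate F8. CrO3/H2SO4 in acetone at 0 °C hydrolyses and oxidises the acetal directly to 19.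

**Further compounds**
F1 | step 9 | (5R,6R)-5-{[tert-butyl(dimethyl)silyl]oxy}-6-[(2S,4S,6E)-4,6-dimethyloct-6-en-2-yl]oxan-2-ol | C/C=C(\C)C[C@@H](C)C[C@H](C)[C@H]1OC(O)CC[C@H]1O[Si](C)(C)C(C)(C)C
F2 | step 8 | (3S,4R,5S,7S,9E)-3-{[tert-butyl(dimethyl)silyl]oxy}-5,7,9-trimethylundeca-1,9-dien-4-ol | C/C=C(\C)C[C@@H](C)C[C@H](C)[C@@H](O)[C@@H](O[Si](C)(C)C(C)(C)C)C=C
F3 | step 8 | (5S,6R)-5-{[tert-butyl(dimethyl)silyl]oxy}-6-[(2S,4S,6E)-4,6-dimethyloct-6-en-2-yl]oxan-2-ol | C/C=C(\C)C[C@@H](C)C[C@H](C)[C@H]1OC(O)CC[C@@H]1O[Si](C)(C)C(C)(C)C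
F4 | step 8 | (5S,6R)-5-{[tert-butyl(dimethyl)silyl]oxy}-6-[(2S,4S,6E)-4,6-dimethyloct-6-en-2-yl]oxan-2-one | C/C=C(\C)C[C@@H](C)C[C@H](C)[C@H]1OC(=O)CC[C@@H]1O[Si](C)(C)C(C)(C)C
F5 | step 8 | (5S,6R)-6-[(2S,4S,6E)-4,6-dimethyloct-6-en-2-yl]-5-hydroxyoxan-2-one | C/C=C(\C)C[C@@H](C)C[C@H](C)[C@H]1OC(=O)CC[C@@H]1O
F6 | step 10 | tert-butyl{[(2R,3R)-2-[(2S,4S,6E)-4,6-dimethyloct-6-en-2-yl]-6-methoxyoxan-3-yl]oxy}dimethylsilane | C/C=C(\C)C[C@@H](C)C[C@H](C)[C@H]1OC(OC)CC[C@H]1O[Si](C)(C)C(C)(C)C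
F7 | step 10 | (2R,3R)-2-[(2S,4S,6E)-4,6-dimethyloct-6-en-2-yl]-6-methoxyoxan-3-ol | C/C=C(\C)C[C@@H](C)C[C@H](C)[C@H]1OC(OC)CC[C@H]1O
F8 | step 10 | (2R,3R)-2-[(2S,4S,6E)-4,6-dimethyloct-6-en-2-yl]-6-methoxyoxan-3-yl 2-(diethoxyphosphoryl)acetate | C/C=C(\C)C[C@@H](C)C[C@H](C)[C@H]1OC(OC)CC[C@H]1OC(=O)CP(=O)(OCC)OCC
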